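**Retrosynthetic overview**

1. Target 24 ← Friedel–Crafts C-acylation (C1–CO bond of ring A) of the symmetric 2-(4-methylpentyl)resorcinol 21 with acid chloride 23; the dichloropyrrole (ring B) is bought intact.
2. 21 ← 20 ← 17 by O-demethylation and reductive removal of a benzylic dimethylamino group.
3. 17 ← one-flask union of 3-methoxybenzyne (from silyl triflate 8), DMF 12 and bis(3-methylbutyl)zinc 11, forming C4–O, C3–C1' and C1'–C2'.
4. 8 ← 3-methoxyphenol 1 by carbamate-directed silylation at the carbon between the two oxygens; no ring is built in the route (ring A comes from 1, ring B from 22).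
5. Feature: in ring A (C1 acyl, C2 OH, C3 4-methylpentyl, C4 OH) the chain-bearing C3 lies between the oxygenated C2 and C4. This maps onto 3-methoxybenzyne: its methoxy carbon becomes C2, the adjacent aryne carbon becomes C3 (new C–C) and the remote aryne carbon becomes C4 (new C–O).

Key step: step 5

Remark: the target has no stereocentre; the benzylic centre created in step 5 is racemic and becomes CH2 in step 6.

**Step 1**
Reactants: 1 3-methoxyphenol
Product: 2 3-methoxyphenyl N-isopropylcarbamate
Conditions: i-PrNCO, Et3N (cat.), CH2Cl2, rt
Reagents that add atoms: isopropyl isocyanate, CC(C)N=C=O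
Why: Base-catalysed addition of the phenol O–H to the isocyanate (carbamoylation) should install a directing group that can later be removed under mild conditions.

**Step 2**
Reactants: 2 3-methoxyphenyl N-isopropylcarbamate
Product: 6 3-methoxy-2-(trimethylsilyl)phenyl N-isopropylcarbamate, via N-silyl carbamate 3 (not isolated), via aryllithium 4 (not isolated), via N-silyl C-silyl carbamate 5 (not isolated)
Conditions: TBSOTf, TMEDA, Et2O, 0 °C → rt; n-BuLi, TMEDA, −78 °C; TMSCl, −78 °C → rt; aq. NaHSO4
Reagents that add atoms: chlorotrimethylsilane, C[Si](C)(C)Cl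
Why: After in situ N-silylation masks the N–H, directed ortho-metalation should occur at C2, which is activated by both the methoxy and the carbamate oxygen, and the aryllithium is trapped by TMSCl before the N–Si bond is hydrolysed on acidic work-up.

**Step 3**
Reactants: 6 3-methoxy-2-(trimethylsilyl)phenyl N-isopropylcarbamate
Product: 8 3-methoxy-2-(trimethylsilyl)phenyl trifluoromethanesulfonate, via silylphenol 7 (not isolated)
Conditions: Et2NH, DBU, MeCN, 40 °C; then PhNTf2, 40 °C
Reagents that add atoms: N-phenylbis(trifluoromethanesulfonimide), O=S(=O)(N(c1ccccc1)S(=O)(=O)C(F)(F)F)C(F)(F)F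
Why: DBU should trigger E1cB loss of isopropyl isocyanate (scavenged by Et2NH as a urea) and the freed phenoxide is O-sulfonylated by PhNTf2, a carbamate cleavage and triflation that uses neither acid nor fluoride and so spares the C–Si bond.

**Step 4**
Reactants: 9 1-bromo-3-methylbutane (2 equiv per molecule of product)
Product: 11 bis(3-methylbutyl)zinc, via Grignard reagent 10 (not isolated)
Conditions: Mg turnings, Et2O, reflux; ZnCl2 (0.5 equiv relative to the Grignard reagent), Et2O, 0 °C → rt; 1,4-dioxane, filtration under argon, solution titrated
Reagents that add atoms: zinc chloride, Cl[Zn]Cl; 1-bromo-3-methylbutane (the second equivalent of 9), CC(C)CCBr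
Why: Grignard formation followed by transmetalation, in which two molecules of 10 each transfer a 3-methylbutyl group to one ZnCl2, gives the dialkylzinc, and dioxane precipitates the magnesium halides so that a salt-free reagent enters the key step.

**Step 5**
Reactants: 8 3-methoxy-2-(trimethylsilyl)phenyl trifluoromethanesulfonate; 12 N,N-dimethylformamide (reactant and solvent); 11 bis(3-methylbutyl)zinc
Product: 17 racemic 2-[1-(dimethylamino)-4-methylpentyl]-3-methoxyphenol, via 3-methoxybenzyne 13 (not isolated), via benzoxetene 14 (not isolated), via ortho-quinone methide 15 (not isolated), via zinc phenoxide 16 (not isolated)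
Conditions: CsF (3 equiv), 11 (3 equiv), DMF, 25 °C; then aq. NH4Cl
Reagents that add atoms: none
Why: CsF attacks the silicon of 8 and triflate leaves to give 3-methoxybenzyne 13, whose aryne carbon remote from the methoxy group is attacked by the carbonyl oxygen of DMF while the aryl anion generated next to the methoxy-bearing carbon closes on the iminium carbon. The only ring closed is the transient four-membered benzoxetene 14 (stepwise formal [2+2], 4-exo attack of the aryl anion on C=N+), which opens by 4π-electrocyclic cleavage to the aminomethylene ortho-quinone methide 15 and so is absent from 17. Dialkylzinc 11 then transfers one 3-methylbutyl group to the exocyclic carbon of 15 (1,4-addition driven by rearomatisation) to give zinc phenoxide 16, which is protonated on work-up. The closest known reaction type is the three-component coupling of arynes, formamides and dialkylzincs (aryne insertion into the formamide C=O bond, then conjugate alkylation of the ortho-quinone methide). The new benzylic stereocentre is formed without a controlling element, so 17 is racemic, which does not matter because this carbon becomes CH2 in step 6. The selectivity needed is regiochemical, oxygen at the distal and carbon at the proximal aryne carbon, and the inductively withdrawing methoxy group should secure it by distorting the aryne so that the nucleophile attacks the carbon meta to OMe and the carbanion develops ortho to it.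

**Step 6**
Reactants: 17 racemic 2-[1-(dimethylamino)-4-methylpentyl]-3-methoxyphenol
Product: 20 3-methoxy-2-(4-methylpentyl)phenol, via methiodide 18 (not isolated), via ortho-quinone methide 19 (not isolated)
Conditions: MeI, MeCN, rt; evaporate; NaBH4, EtOH, 0 → 60 °C
Reagents that add atoms: none
Why: N-Methylation turns the amine into a leaving group, the phenoxide formed under NaBH4 expels trimethylamine by 1,4-elimination, and hydride adds to the exocyclic carbon of the resulting ortho-quinone methide (reductive deamination of a phenolic Mannich-base methiodide).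

**Step 7**
Reactants: 20 3-methoxy-2-(4-methylpentyl)phenol
Product: 21 2-(4-methylpentyl)benzene-1,3-diol
Conditions: BBr3, CH2Cl2, −78 °C → rt; H2O
Reagents that add atoms: none
Why: Lewis-acid cleavage of the aryl methyl ether by BBr3 (bromide attack on the O-methyl of the boron-complexed ether) should give the C2-symmetric resorcinol, with nothing else in the molecule sensitive to the reagent.

**Step 8**
Reactants: 22 4,5-dichloro-1H-pyrrole-2-carboxylic acid
Product: 23 4,5-dichloro-1H-pyrrole-2-carbonyl chloride
Conditions: (COCl)2, DMF (cat.), CH2Cl2, 0 °C → rt; evaporate, used crude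
Reagents that add atoms: oxalyl chloride, O=C(Cl)C(=O)Cl
Why: Acid chloride formation through the Vilsmeier-type chloroiminium catalyst should be clean because the electron-poor dichloropyrrole is a weak nucleophile at both N and C3.

**Step 9**
Reactants: 21 2-(4-methylpentyl)benzene-1,3-diol; 23 4,5-dichloro-1H-pyrrole-2-carbonyl chloride
Product: 24 (4,5-dichloro-1H-pyrrol-2-yl)[2,4-dihydroxy-3-(4-methylpentyl)phenyl]methanone
Conditions: AlCl3 (4 equiv), 1,2-dichloroethane, 0 → 60 °C; ice, aq. HCl
Reagents that add atoms: none
Why: Friedel–Crafts acylation of the resorcinol can only occur at the two equivalent positions ortho to one hydroxyl and para to the other (C5 is meta to both), so one regioisomer is expected, and the chelated ortho-hydroxy ketone resists a second acylation.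

**Compound list**

1 | 3-methoxyphenol | COc1cccc(O)c1 | starting material
2 | 3-methoxyphenyl N-isopropylcarbamate | COc1cccc(OC(=O)NC(C)C)c1 | intermediate
3 | 3-methoxyphenyl N-(tert-butyldimethylsilyl)-N-isopropylcarbamate | COc1cccc(OC(=O)N(C(C)C)[Si](C)(C)C(C)(C)C)c1 | intermediate
4 | 2-lithio-3-methoxyphenyl N-(tert-butyldimethylsilyl)-N-isopropylcarbamate | COc1cccc(OC(=O)N(C(C)C)[Si](C)(C)C(C)(C)C)c1[Li] | intermediate
5 | 3-methoxy-2-(trimethylsilyl)phenyl N-(tert-butyldimethylsilyl)-N-isopropylcarbamate | COc1cccc(OC(=O)N(C(C)C)[Si](C)(C)C(C)(C)C)c1[Si](C)(C)C | intermediate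
6 | 3-methoxy-2-(trimethylsilyl)phenyl N-isopropylcarbamate | COc1cccc(OC(=O)NC(C)C)c1[Si](C)(C)C | intermediate
7 | 3-methoxy-2-(trimethylsilyl)phenol (present as its DBU-H phenoxide) | COc1cccc(O)c1[Si](C)(C)C | intermediate
8 | 3-methoxy-2-(trimethylsilyl)phenyl trifluoromethanesulfonate | COc1cccc(OS(=O)(=O)C(F)(F)F)c1[Si](C)(C)C | intermediate
9 | 1-bromo-3-methylbutane | CC(C)CCBr | starting material
10 | (3-methylbutyl)magnesium bromide | CC(C)CC[Mg]Br | intermediate
11 | bis(3-methylbutyl)zinc | CC(C)CC[Zn]CCC(C)C | intermediate
12 | N,N-dimethylformamide | CN(C)C=O | starting material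
13 | 3-methoxybenzyne (1-methoxycyclohexa-1,3-dien-5-yne form) | COC1=CC=CC#C1 | intermediate
14 | 3-methoxy-N,N-dimethyl-2H-benzo[b]oxet-2-amine | COc1cccc2OC(N(C)C)c12 | intermediate
15 | 6-[(dimethylamino)methylidene]-5-methoxycyclohexa-2,4-dien-1-one | COC1=CC=CC(=O)C1=CN(C)C | intermediate
16 | (3-methylbutyl)zinc 2-[1-(dimethylamino)-4-methylpentyl]-3-methoxyphenoxide | CC(C)CCC(N(C)C)c1c(O[Zn]CCC(C)C)cccc1OC | intermediate
17 | racemic 2-[1-(dimethylamino)-4-methylpentyl]-3-methoxyphenol | CC(C)CCC(N(C)C)c1c(O)cccc1OC | intermediate
18 | 1-(2-hydroxy-6-methoxyphenyl)-N,N,N,4-tetramethylpentan-1-aminium iodide (racemic) | CC(C)CCC(c1c(O)cccc1OC)[N+](C)(C)C.[I-] | intermediate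
19 | 5-methoxy-6-(4-methylpentylidene)cyclohexa-2,4-dien-1-one | COC1=CC=CC(=O)C1=CCCC(C)C | intermediate
20 | 3-methoxy-2-(4-methylpentyl)phenol | CC(C)CCCc1c(O)cccc1OC | intermediate
21 | 2-(4-methylpentyl)benzene-1,3-diol | CC(C)CCCc1c(O)cccc1O | intermediate
22 | 4,5-dichloro-1H-pyrrole-2-carboxylic acid | OC(=O)c1cc(Cl)c(Cl)[nH]1 | starting material
23 | 4,5-dichloro-1H-pyrrole-2-carbonyl chloride | O=C(Cl)c1cc(Cl)c(Cl)[nH]1 | intermediate
24 | (4,5-dichloro-1H-pyrrol-2-yl)[2,4-dihydroxy-3-(4-methylpentyl)phenyl]methanone | CC(C)CCCc1c(O)ccc(C(=O)c2cc(Cl)c(Cl)[nH]2)c1O | target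

**Step count and risks**

Total steps: 9. Longest linear sequence: 7 (steps 1, 2, 3, 5, 6, 7, 9); steps 4 and 8 prepare the two side components.

Steps most likely to fail:

Step 5. A higher dialkylzinc with β-hydrogens may deliver hydride instead of the alkyl group to the ortho-quinone methide, or transfer its alkyl group too slowly, so that the quinone methide is consumed by the amine or phenoxide already formed; partial loss of regiocontrol in the capture of the aryne by DMF is a second concern. The fallback leaves the aryne chemistry and sets out from 1. O-Methylation (MeI, K2CO3, acetone) would give 1,3-dimethoxybenzene F1. Lithiation between the two methoxy groups (n-BuLi, THF, 0 °C → rt) and alkylation with 1-bromo-4-methylpentane would give 1,3-dimethoxy-2-(4-methylpentyl)benzene F2. Excess BBr3 in CH2Cl2 would cleave both ethers, and the route is rejoined at 21.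

Step 6. The ortho-quinone methide may tautomerise to the alkenylphenol or dimerise by hetero-Diels–Alder reaction before hydride captures it, and quaternisation of the hindered amine flanked by two ortho substituents may be slow. The fallback sets out from 17 and removes nitrogen by elimination instead of reduction. mCPBA (CH2Cl2, 0 °C) would give 1-(2-hydroxy-6-methoxyphenyl)-N,N,4-trimethylpentan-1-amine N-oxide F3. Heating in toluene would effect Cope syn-elimination to (E)-3-methoxy-2-(4-methylpent-1-en-1-yl)phenol F4. Hydrogenation (H2, Pd/C (palladium on carbon), EtOAc) would saturate the alkene, and the route is rejoined at 20.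

Step 9. Acylation may stop at oxygen without migration to carbon, the acid chloride may condense with itself through the pyrrole nitrogen, or the aluminium-complexed resorcinol may be too deactivated. The fallback sets out from 23 (with 21 as partner) and replaces the acylium electrophile by a nitrilium one. Aqueous NH3 would convert 23 into 4,5-dichloro-1H-pyrrole-2-carboxamide F5, and dehydration with POCl3 would give 4,5-dichloro-1H-pyrrole-2-carbonitrile F6. Houben–Hoesch reaction of F6 with 21 (ZnCl2, HCl gas, Et2O, 0 °C) would give (4,5-dichloro-1H-pyrrol-2-yl)[2,4-dihydroxy-3-(4-methylpentyl)phenyl]methaniminium chloride F7, which is hydrolysed in warm water, and the route is rejoined at 24.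

**Further compounds**

F1 | step 5 | 1,3-dimethoxybenzene | COc1cccc(OC)c1
F2 | step 5 | 1,3-dimethoxy-2-(4-methylpentyl)benzene | CC(C)CCCc1c(OC)cccc1OC
F3 | step 6 | 1-(2-hydroxy-6-methoxyphenyl)-N,N,4-trimethylpentan-1-amine N-oxide | CC(C)CCC(c1c(O)cccc1OC)[N+](C)(C)[O-]
F4 | step 6 | (E)-3-methoxy-2-(4-methylpent-1-en-1-yl)phenol | CC(C)C/C=C/c1c(O)cccc1OC
F5 | step 9 | 4,5-dichloro-1H-pyrrole-2-carboxamide | NC(=O)c1cc(Cl)c(Cl)[nH]1
F6 | step 9 | 4,5-dichloro-1H-pyrrole-2-carbonitrile | N#Cc1cc(Cl)c(Cl)[nH]1
F7 | step 9 | (4,5-dichloro-1H-pyrrol-2-yl)[2,4-dihydroxy-3-(4-methylpentyl)phenyl]methaniminium chloride | CC(C)CCCc1c(O)ccc(C(=[NH2+])c2cc(Cl)c(Cl)[nH]2)c1O.[Cl-]
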